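**Plan**
1. Retrosynthesis: cut C11–C12 (sp3–sp2 coupling), strip the C6/C7/C8 oxygens and C11 back to a bicyclic enone (C9 ketone, C7=C8), then cut C5–C10 and C7–C8 together to an acyclic keto enal.
2. Enabling feature: C9 of ring B lies between C8 and C10, so a C9 ketone makes both of its alpha-carbons nucleophiles. C5 and C7 are the beta- and carbonyl carbons of a 2-enal, and the C1–C4 chain (C4 quaternary, so no gamma-hydrogen) ties the two three-carbon units together.
3. Forward: pentan-3-one and a bromo ester give the keto enal in four steps. One amine-catalysed Michael/Mannich-elimination cascade then closes ring A (C5–C10) and ring B (C7–C8).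
4. Then: methyl addition and oxidative transposition (C11 in, C7=O), Rubottom oxidation at C6, deconjugative hydroxylation at C8, reduction and acetylation at C7, hydroboration/Suzuki coupling with a (Z)-dienyl iodide.
5. Stereochemistry: C5 from the chiral imidazolidinone catalyst, C10 relayed from C5 in the cyclization. C6, C8 and C9 follow from reagent attack anti to the axial C10 methyl, C7 from axial hydride delivery, and the 12Z alkene from a hydroxyl-directed carbometalation.

Key step: step 5

Numbering: locants are drimane/labdane locants (ring carbons C1–C10; C11 on C9; "C10 methyl" and "C8 methyl" are named as such).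
Assumption: the (2R,5R)-imidazolidinone is taken to direct the nucleophile to the Re face of the enal beta-carbon (C5), by analogy with its known sense of induction with (E)-but-2-enal; the (2S,5S)-catalyst would be used if the opposite sense were found.
Assumption: the bromo ester and the reagents named are taken as commercially available.

Step 1
Reactants: 1 pentan-3-one; 2 ethyl 5-bromo-2,2-dimethylpentanoate
Product: 3 ethyl 2,2,6-trimethyl-7-oxononanoate (racemic)
Conditions: LiN(i-Pr)2, THF, −78 °C; then 2, DMPU, −78 to 0 °C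
Reagents that add atoms: none
Why: The kinetic lithium enolate of the symmetrical ketone is alkylated by the unhindered primary bromide (SN2 enolate alkylation), and the new stereocenter (later C10) may stay racemic because it is re-enolized in step 5.

Step 2
Reactants: 3 ethyl 2,2,6-trimethyl-7-oxononanoate
Product: 4 2,2,6-trimethylnonane-1,7-diol (mixture of diastereomers)
Conditions: LiAlH4, THF, 0 °C to rt
Reagents that add atoms: none
Why: LiAlH4 reduces the neopentyl ester and the ketone together (hydride reduction), so the two carbonyl groups need not be differentiated.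

Step 3
Reactants: 4 2,2,6-trimethylnonane-1,7-diol
Product: 5 2,2,6-trimethyl-7-oxononanal (racemic)
Conditions: Dess–Martin periodinane, NaHCO3, CH2Cl2, 0 °C to rt
Reagents that add atoms: none
Why: Dess–Martin oxidation returns both alcohols to the carbonyl level under buffered, non-enolizing conditions, so the keto aldehyde should not undergo aldol cyclization.

Step 4
Reactants: 5 2,2,6-trimethyl-7-oxononanal
Product: 6 (E)-4,4,8-trimethyl-9-oxoundec-2-enal (racemic at C8)
Conditions: Ph3P=CHCHO, toluene, 90 °C
Reagents that add atoms: (triphenylphosphoranylidene)acetaldehyde O=CC=P(c1ccccc1)(c1ccccc1)c1ccccc1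
Why: The stabilized ylide reacts only with the non-enolizable aldehyde and should give the (E)-enal (Wittig olefination), leaving the ketone untouched.

Step 5
Reactants: 6 (E)-4,4,8-trimethyl-9-oxoundec-2-enal
Product: 8 (4aR,8aR)-2,5,5,8a-tetramethyl-4a,5,6,7,8,8a-hexahydronaphthalen-1(4H)-one, via keto aldehyde 7 (not isolated)
Conditions: (2R,5R)-5-benzyl-2-tert-butyl-3-methylimidazolidin-4-one (20 mol%), CF3CO2H (20 mol%), CHCl3/i-PrOH, high dilution, 40 °C
Reagents that add atoms: none
Why: Proposed new method: the amine condenses with the enal to an (E)-iminium ion whose C5 is attacked by the more substituted enol of the ketone (C10) in a 6-(enolexo)-exo-trig Michael addition that closes ring A; the resulting enamine is protonated to the C7 iminium ion (7 in hydrolysed form), which the C8 enol attacks in a 6-(enolendo)-exo-trig Mannich closure of ring B, and beta-elimination of the catalyst gives the conjugated enone. The closest known reaction types are iminium-catalysed conjugate additions of enol-type carbon nucleophiles to (E)-enals and amine-catalysed Robinson-type alpha,alpha'-annulations of ketones with enals; new is an unactivated alpha-branched ketone acting as the intramolecular nucleophile and forming a quaternary carbon. C5 is set by the catalyst, whose benzyl group shields one face of the iminium ion so that C10 adds to the Re face of C5 (5R); C10 is set relative to C5 in a chair-like transition state with the enol carbon C9 and the iminium carbon C6 both pseudo-equatorial, which puts the C10 methyl trans to H-5 (10R). The step needs each alpha-carbon of the ketone to react at the right electrophile, which ring size secures (C10 reaches C5 and C8 reaches C7 only through six-membered rings), and 1,4- before 1,2-addition, which the iminium ion secures. The quaternary C4 leaves the enal without gamma-hydrogens, so no dienamine pathway competes.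

Step 6
Reactants: 8 (4aR,8aR)-2,5,5,8a-tetramethyl-4a,5,6,7,8,8a-hexahydronaphthalen-1(4H)-one
Product: 9 (5R,9R,10R)-drim-7-en-9-ol
Conditions: MeLi, CeCl3, THF, −78 °C
Reagents that add atoms: methyllithium [Li]C
Why: The organocerium reagent from MeLi and CeCl3 adds 1,2 to the hindered enone carbonyl without enolization (carbonyl addition), from the face anti to the C10 methyl, and the carbinol configuration is erased in step 7.

Step 7
Reactants: 9 (5R,9R,10R)-drim-7-en-9-ol
Product: 10 (5R,10R)-drim-8-en-7-one
Conditions: pyridinium chlorochromate (C5H5NH[CrO3Cl]), 4 Å molecular sieves, CH2Cl2, rt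
Reagents that add atoms: pyridinium chlorochromate [O-][Cr](=O)(=O)Cl.c1cc[nH+]cc1
Why: The tertiary allylic chromate ester undergoes a [3,3]-sigmatropic shift and oxidation (Babler–Dauben oxidative transposition), which puts the carbonyl on C7 and leaves the new methyl (C11) on C9 of a tetrasubstituted enone.

Step 8
Reactants: 10 (5R,10R)-drim-8-en-7-one
Product: 12 (5R,6S,10R)-6-[(triethylsilyl)oxy]drim-8-en-7-one, via silyl dienol ether 11 (not isolated)
Conditions: LiN(i-Pr)2, THF, −78 °C; Et3SiCl; then 3-ClC6H4CO3H, NaHCO3, CH2Cl2, −20 °C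
Reagents that add atoms: chlorotriethylsilane CC[Si](Cl)(CC)CC; 3-chloroperbenzoic acid OOC(=O)c1cccc(Cl)c1
Why: Kinetic deprotonation at C6 gives the cross-conjugated silyl dienol ether, whose enol ether double bond is epoxidized from the face anti to the axial C4 and C10 methyls, and silyl migration gives the equatorial 6-silyloxy ketone (Rubottom oxidation; 6S is also the thermodynamic epimer).

Step 9
Reactants: 12 (5R,6S,10R)-6-[(triethylsilyl)oxy]drim-8-en-7-one
Product: 13 (5R,6S,8R,10R)-8-hydroxy-6-[(triethylsilyl)oxy]drim-9(11)-en-7-one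
Conditions: KN(SiMe3)2, THF, −78 to −40 °C; then 3-phenyl-2-(phenylsulfonyl)oxaziridine, −78 °C
Reagents that add atoms: 3-phenyl-2-(phenylsulfonyl)oxaziridine O=S(=O)(N1OC1c1ccccc1)c1ccccc1
Why: With C6 now a hindered silyloxy methine, the base should remove a C11 proton to give the extended potassium dienolate, which the oxaziridine hydroxylates at its alpha-carbon C8 from the face anti to the C10 methyl (deconjugative alpha-hydroxylation), setting 8R and moving the alkene to C9=C11.

Step 10
Reactants: 13 (5R,6S,8R,10R)-8-hydroxy-6-[(triethylsilyl)oxy]drim-9(11)-en-7-one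
Product: 14 (5R,6S,7R,8R,10R)-6-[(triethylsilyl)oxy]drim-9(11)-ene-7,8-diol
Conditions: NaBH4, CeCl3·7H2O, MeOH, −40 °C
Reagents that add atoms: none
Why: Hydride is delivered axially to C7 from the face that carries only H-5, away from the axial C8 methyl, so the equatorial 7R alcohol should result (Luche reduction).

Step 11
Reactants: 14 (5R,6S,7R,8R,10R)-6-[(triethylsilyl)oxy]drim-9(11)-ene-7,8-diol
Product: 15 (5R,6S,7R,8R,10R)-8-hydroxy-6-[(triethylsilyl)oxy]drim-9(11)-en-7-yl acetate
Conditions: Ac2O, DMAP, pyridine, CH2Cl2, rt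
Reagents that add atoms: acetic anhydride CC(=O)OC(C)=O
Why: DMAP-catalysed acetylation esterifies the secondary 7-hydroxyl while the tertiary allylic 8-hydroxyl does not react (chemoselective acylation).

Step 12
Reactants: 15 (5R,6S,7R,8R,10R)-8-hydroxy-6-[(triethylsilyl)oxy]drim-9(11)-en-7-yl acetate
Product: 16 (5R,6S,7R,8R,10R)-6,8-dihydroxydrim-9(11)-en-7-yl acetate
Conditions: HF·pyridine, pyridine, THF, 0 °C
Reagents that add atoms: none
Why: Buffered HF·pyridine cleaves the triethylsilyl ether (fluoride desilylation) under conditions too mild for acetyl migration or ionization of the tertiary allylic alcohol.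

Step 13
Reactants: 17 prop-2-yn-1-ol
Product: 18 (Z)-3-iodo-2-methylprop-2-en-1-ol
Conditions: MeMgBr, CuI (10 mol%), THF, 0 °C to rt; then I2, −78 to 0 °C
Reagents that add atoms: methylmagnesium bromide C[Mg]Br; iodine II
Why: Copper-catalysed, alkoxide-directed anti carbomagnesiation places the methyl on C2 and magnesium on C3 cis to the CH2O group, and iodinolysis with retention gives the (Z)-iodoalkene (carbometalation/iodination).

Step 14
Reactants: 18 (Z)-3-iodo-2-methylprop-2-en-1-ol
Product: 19 (Z)-3-iodo-2-methylprop-2-enal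
Conditions: MnO2, CH2Cl2, rt, dark
Reagents that add atoms: none
Why: MnO2 oxidizes the allylic alcohol to the enal under neutral conditions that should leave the iodoalkene geometry intact (allylic oxidation).

Step 15
Reactants: 19 (Z)-3-iodo-2-methylprop-2-enal
Product: 20 (Z)-1-iodo-2-methylbuta-1,3-diene
Conditions: Ph3PCH3Br, KN(SiMe3)2, THF, −78 to 0 °C; used as a solution
Reagents that add atoms: methyltriphenylphosphonium bromide C[P+](c1ccccc1)(c1ccccc1)c1ccccc1.[Br-]
Why: The non-stabilized ylide methylenates the aldehyde (Wittig reaction) without touching the iodoalkene, so the Z geometry is carried into the diene.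

Step 16
Reactants: 16 (5R,6S,7R,8R,10R)-6,8-dihydroxydrim-9(11)-en-7-yl acetate; 20 (Z)-1-iodo-2-methylbuta-1,3-diene
Product: 22 (5R,6S,7R,8R,9S,10R,12Z)-6,8-dihydroxylabda-12,14-dien-7-yl acetate, via alkylborane 21 (not isolated)
Conditions: 9-BBN (4 equiv), THF, rt to 50 °C; then 20, PdCl2(dppf), AsPh3, K3PO4 (aq), DMF, rt
Reagents that add atoms: none
Why: 9-BBN adds to the exocyclic alkene from the face anti to the axial C8 and C10 methyls, putting boron on C11 and hydrogen on C9 (9S), and the B-alkyl Suzuki–Miyaura coupling joins C11 to C12 with retention of the Z-iodoalkene geometry.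

**Compound list**
1 | pentan-3-one | CCC(=O)CC | starting material
2 | ethyl 5-bromo-2,2-dimethylpentanoate | CCOC(=O)C(C)(C)CCCBr | starting material
3 | ethyl 2,2,6-trimethyl-7-oxononanoate (racemic) | CCOC(=O)C(C)(C)CCCC(C)C(=O)CC | intermediate
4 | 2,2,6-trimethylnonane-1,7-diol (mixture of diastereomers) | OCC(C)(C)CCCC(C)C(O)CC | intermediate
5 | 2,2,6-trimethyl-7-oxononanal (racemic) | O=CC(C)(C)CCCC(C)C(=O)CC | intermediate
6 | (E)-4,4,8-trimethyl-9-oxoundec-2-enal (racemic at C8) | O=C/C=C/C(C)(C)CCCC(C)C(=O)CC | intermediate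
7 | 2-[(1R,6R)-2,2,6-trimethyl-6-propanoylcyclohexyl]acetaldehyde (not isolated) | O=CC[C@@H]1C(C)(C)CCC[C@@]1(C)C(=O)CC | intermediate
8 | (4aR,8aR)-2,5,5,8a-tetramethyl-4a,5,6,7,8,8a-hexahydronaphthalen-1(4H)-one (trans-fused; C9 ketone, C7=C8) | O=C1C(C)=CC[C@@H]2C(C)(C)CCC[C@]21C | intermediate
9 | (5R,9R,10R)-drim-7-en-9-ol | C[C@@]1(O)C(C)=CC[C@@H]2C(C)(C)CCC[C@]21C | intermediate
10 | (5R,10R)-drim-8-en-7-one | O=C1C[C@@H]2C(C)(C)CCC[C@@]2(C)C(C)=C1C | intermediate
11 | (5R,10R)-7-[(triethylsilyl)oxy]drima-6,8-diene (not isolated) | CC[Si](CC)(CC)OC1=C[C@@H]2C(C)(C)CCC[C@@]2(C)C(C)=C1C | intermediate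
12 | (5R,6S,10R)-6-[(triethylsilyl)oxy]drim-8-en-7-one | O=C1[C@@H](O[Si](CC)(CC)CC)[C@@H]2C(C)(C)CCC[C@@]2(C)C(C)=C1C | intermediate
13 | (5R,6S,8R,10R)-8-hydroxy-6-[(triethylsilyl)oxy]drim-9(11)-en-7-one | C=C1[C@@](C)(O)C(=O)[C@@H](O[Si](CC)(CC)CC)[C@@H]2C(C)(C)CCC[C@]21C | intermediate
14 | (5R,6S,7R,8R,10R)-6-[(triethylsilyl)oxy]drim-9(11)-ene-7,8-diol | C=C1[C@@](C)(O)[C@H](O)[C@@H](O[Si](CC)(CC)CC)[C@@H]2C(C)(C)CCC[C@]21C | intermediate
15 | (5R,6S,7R,8R,10R)-8-hydroxy-6-[(triethylsilyl)oxy]drim-9(11)-en-7-yl acetate | C=C1[C@@](C)(O)[C@H](OC(C)=O)[C@@H](O[Si](CC)(CC)CC)[C@@H]2C(C)(C)CCC[C@]21C | intermediate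
16 | (5R,6S,7R,8R,10R)-6,8-dihydroxydrim-9(11)-en-7-yl acetate | C=C1[C@@](C)(O)[C@H](OC(C)=O)[C@@H](O)[C@@H]2C(C)(C)CCC[C@]21C | intermediate
17 | prop-2-yn-1-ol | C#CCO | starting material
18 | (Z)-3-iodo-2-methylprop-2-en-1-ol | OC/C(C)=C\I | intermediate
19 | (Z)-3-iodo-2-methylprop-2-enal | O=C/C(C)=C\I | intermediate
20 | (Z)-1-iodo-2-methylbuta-1,3-diene | C=C/C(C)=C\I | intermediate
21 | (5R,6S,7R,8R,9S,10R)-11-(9-borabicyclo[3.3.1]nonan-9-yl)-6,8-dihydroxydriman-7-yl acetate (not isolated) | C(B3C4CCCC3CCC4)[C@@H]1[C@@](C)(O)[C@H](OC(C)=O)[C@@H](O)[C@@H]2C(C)(C)CCC[C@]21C | intermediate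
22 | (5R,6S,7R,8R,9S,10R,12Z)-6,8-dihydroxylabda-12,14-dien-7-yl acetate | C=C/C(C)=C\C[C@@H]1[C@@](C)(O)[C@H](OC(C)=O)[C@@H](O)[C@@H]2C(C)(C)CCC[C@]21C | target

**Totals**
Total step count: 16. Longest linear sequence: 13 steps (steps 1–12 and 16).

**Steps most likely to fail**

Step 5 (Proposed new method). The conjugate addition at the neopentyl beta-carbon may be too slow, or facial control by the catalyst may be poor. The fallback sets out from 5 and comes back at 10. Horner–Wadsworth–Emmons reaction of 5 with trimethyl phosphonoacetate (LiCl, DBU, MeCN) gives methyl (E)-4,4,8-trimethyl-9-oxoundec-2-enoate F1. Condensation with (S)-1-phenylethylamine gives the ketimine methyl (E)-4,4,8-trimethyl-9-{[(1S)-1-phenylethyl]imino}undec-2-enoate F2. On heating, its more substituted secondary enamine tautomer adds to the tethered enoate (auxiliary-controlled aza-ene-type Michael addition, the established route to alpha-quaternary ketones), and aqueous acetic acid releases methyl 2-[(1R,6R)-2,2,6-trimethyl-6-propanoylcyclohexyl]acetate F3. KOt-Bu-mediated Dieckmann-type cyclization closes ring B to (4aR,8aR)-2,5,5,8a-tetramethylhexahydronaphthalene-1,3(2H,4H)-dione F4. O-Methylation at the less hindered oxygen (trimethyl orthoformate, MeOH, TsOH) gives (4aR,8aR)-3-methoxy-2,5,5,8a-tetramethyl-4a,5,6,7,8,8a-hexahydronaphthalen-1(4H)-one F5. MeLi/CeCl3 addition and acidic work-up (Stork–Danheiser transposition) then give 10.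

Step 9. Hydroxylation may occur at the gamma-carbon C11 instead of C8, or the base may deprotonate C6. The fallback sets out from 12 and comes back at 15. Luche reduction (NaBH4, CeCl3) gives (5R,6S,7S,10R)-6-[(triethylsilyl)oxy]drim-8-en-7-ol F6 by axial hydride delivery. Acetylation gives (5R,6S,7S,10R)-6-[(triethylsilyl)oxy]drim-8-en-7-yl acetate F7. Epoxidation with 3-chloroperbenzoic acid from the face anti to the C10 methyl gives (5R,6S,7R,8S,9R,10R)-8,9-epoxy-6-[(triethylsilyl)oxy]driman-7-yl acetate F8. Al(Oi-Pr)3 in hot toluene should open the C9–O bond (the carbon remote from the electron-withdrawing acetoxy group) with loss of a C11 proton, the only beta-hydrogens available, to give 15.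

Step 16. Hydroboration of an alkene flanked by two quaternary carbons may be incomplete, and the basic coupling medium may cause acetyl migration to the 6-hydroxyl. The fallback sets out from 16 and comes back at 22. Hydroformylation (Rh(acac)(CO)2, tris(2,4-di-tert-butylphenyl) phosphite, CO/H2) delivers hydrogen to C9 and the formyl group to C11 from the open face. The aldehyde closes onto the 8-hydroxyl to give the lactol (5R,6S,7R,8R,9S,10R)-6,12-dihydroxy-8,12-epoxy-13,14,15,16-tetranorlabdan-7-yl acetate F9. Stork–Zhao-type olefination with the ylide from (1-iodoethyl)triphenylphosphonium iodide and NaN(SiMe3)2 gives (5R,6S,7R,8R,9S,10R,12Z)-6,8-dihydroxy-13-iodo-14,15-dinorlabd-12-en-7-yl acetate F10. Stille coupling with tributyl(vinyl)stannane (Pd(PPh3)4, CuI, DMF) gives 22.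

**Further compounds**
F1 | step 5 | methyl (E)-4,4,8-trimethyl-9-oxoundec-2-enoate | COC(=O)/C=C/C(C)(C)CCCC(C)C(=O)CC
F2 | step 5 | methyl (E)-4,4,8-trimethyl-9-{[(1S)-1-phenylethyl]imino}undec-2-enoate | COC(=O)/C=C/C(C)(C)CCCC(C)C(CC)=N[C@@H](C)c1ccccc1
F3 | step 5 | methyl 2-[(1R,6R)-2,2,6-trimethyl-6-propanoylcyclohexyl]acetate | COC(=O)C[C@@H]1C(C)(C)CCC[C@@]1(C)C(=O)CC
F4 | step 5 | (4aR,8aR)-2,5,5,8a-tetramethylhexahydronaphthalene-1,3(2H,4H)-dione (C2 epimers) | O=C1C[C@@H]2C(C)(C)CCC[C@@]2(C)C(=O)C1C
F5 | step 5 | (4aR,8aR)-3-methoxy-2,5,5,8a-tetramethyl-4a,5,6,7,8,8a-hexahydronaphthalen-1(4H)-one | O=C1C(C)=C(OC)C[C@@H]2C(C)(C)CCC[C@]21C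
F6 | step 9 | (5R,6S,7S,10R)-6-[(triethylsilyl)oxy]drim-8-en-7-ol | O[C@@H]1[C@@H](O[Si](CC)(CC)CC)[C@@H]2C(C)(C)CCC[C@@]2(C)C(C)=C1C
F7 | step 9 | (5R,6S,7S,10R)-6-[(triethylsilyl)oxy]drim-8-en-7-yl acetate | CC(=O)O[C@@H]1[C@@H](O[Si](CC)(CC)CC)[C@@H]2C(C)(C)CCC[C@@]2(C)C(C)=C1C
F8 | step 9 | (5R,6S,7R,8S,9R,10R)-8,9-epoxy-6-[(triethylsilyl)oxy]driman-7-yl acetate | CC(=O)O[C@@H]1[C@@H](O[Si](CC)(CC)CC)[C@@H]2C(C)(C)CCC[C@@]2(C)[C@@]3(C)O[C@@]13C
F9 | step 16 | (5R,6S,7R,8R,9S,10R)-6,12-dihydroxy-8,12-epoxy-13,14,15,16-tetranorlabdan-7-yl acetate (C12 epimers) | OC1C[C@@H]2[C@@](C)(O1)[C@H](OC(C)=O)[C@@H](O)[C@@H]3C(C)(C)CCC[C@]32C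
F10 | step 16 | (5R,6S,7R,8R,9S,10R,12Z)-6,8-dihydroxy-13-iodo-14,15-dinorlabd-12-en-7-yl acetate | C/C(I)=C/C[C@@H]1[C@@](C)(O)[C@H](OC(C)=O)[C@@H](O)[C@@H]2C(C)(C)CCC[C@]21C
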